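Everything rests on opening the butenolide (ring A: O1, C1 carbonyl, C2, C3, C4) at C3–C4 and O1–C1. The key step exploits that C1–C2–C3 is a β-methoxyacrylate in disguise and C4 an aldehyde carbon: a 3-lithio-3-methoxy-2-methylacrylate adds to an α-silyloxy aldehyde that already carries the whole bis-furyl chain, and the alkoxide lactonises in the same flask, closing ring A and creating a 4,5-anti pair of sp3 centres. That pair is spent afterwards in an anti-elimination of H-4 and the C5 oxygen, which writes the (E)-C4=C5 alkene beside the stereocentre C6; C6 comes unchanged from (S)-citronellal. O-Demethylation and O-sulfation at C3 finish the synthesis.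

Key step: step 13

Remark on numbering: C5 is the exocyclic carbon on C4 and C6 the methyl-bearing stereocentre; these atom numbers are kept for the same atoms in every intermediate.
Assumption: the target is wanted as the free hydrogen sulfate that is drawn; since this is a strong acid next to acid-sensitive furans, it would be released from its pyridinium salt only in the last operation, cold, and otherwise kept as a salt.
Assumption: (S)-citronellal of high enantiomeric purity is taken as the commercial chiral starting material; the centres made at C4 and C5 are temporary and disappear in step 15.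

Step 1
Reactants: 1 3-bromofuran; 2 4-bromofuran-2-carbaldehyde
Product: 4 rac-(4-bromofuran-2-yl)(furan-3-yl)methanol, via furan-3-yllithium 3 (not isolated)
Conditions: n-BuLi, THF, −78 °C; then 2, −78 °C; H2O
Reagents that add atoms: none
Why: Halogen–lithium exchange at −78 °C gives the 3-lithiofuran without migration to C2, and its 1,2-addition to the aldehyde should be much faster than exchange with the ring bromide of 2; the carbinol centre is racemic and is removed in step 2.

Step 2
Reactants: 4 rac-(4-bromofuran-2-yl)(furan-3-yl)methanol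
Product: 5 4-bromo-2-(furan-3-ylmethyl)furan
Conditions: Et3SiH, CF3CO2H, CH2Cl2, −20 °C
Reagents that add atoms: none
Why: Ionic hydrogenation, in which the cation stabilised by two furan rings is trapped by excess silane hydride at low temperature before it can alkylate another furan, while the C–Br bond is inert.

Step 3
Reactants: 6 methyl propionate
Product: 8 methyl (E)-3-methoxy-2-methylacrylate, via sodium formyl enolate 7 (not isolated)
Conditions: NaH, HCO2Me, THF, 0 °C → rt; then Me2SO4, DMF, rt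
Reagents that add atoms: methyl formate, COC=O; dimethyl sulfate, COS(=O)(=O)OC
Why: Crossed Claisen formylation followed by O-methylation of the sodium enolate with a hard electrophile in DMF should give the β-methoxyacrylate, the more stable (E) isomer being purified by distillation.

Step 4
Reactants: 9 (S)-citronellal
Product: 11 (2R,3S)-3,7-dimethyl-2-(phenylaminooxy)oct-6-en-1-ol, via α-aminoxy aldehyde 10 (not isolated)
Conditions: L-proline (20 mol %), PhNO, DMSO, rt; then NaBH4, MeOH, 0 °C
Reagents that add atoms: nitrosobenzene, O=Nc1ccccc1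
Why: Proline-catalysed α-aminoxylation (enamine catalysis), in which the carboxylic acid of L-proline guides the oxygen of nitrosobenzene to one face of the enamine and so sets the new carbinol centre (R) under catalyst control whatever the neighbouring methyl centre, the labile aldehyde being reduced in the flask.

Step 5
Reactants: 11 (2R,3S)-3,7-dimethyl-2-(phenylaminooxy)oct-6-en-1-ol
Product: 12 (2R,3S)-3,7-dimethyloct-6-ene-1,2-diol
Conditions: Zn, AcOH, THF, rt
Reagents that add atoms: none
Why: Reductive N–O cleavage by zinc in acetic acid breaks only the weak N–O bond and leaves the trisubstituted alkene and both stereocentres untouched.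

Step 6
Reactants: 12 (2R,3S)-3,7-dimethyloct-6-ene-1,2-diol
Product: 13 (2R,3S)-1,2-bis(tert-butyldimethylsilyloxy)-3,7-dimethyloct-6-ene
Conditions: TBSOTf, 2,6-lutidine, CH2Cl2, −78 → 0 °C
Reagents that add atoms: tert-butyldimethylsilyl triflate, CC(C)(C)[Si](C)(C)OS(=O)(=O)C(F)(F)F
Why: Silylation with the reactive silyl triflate and a hindered base should cover the primary and the hindered secondary hydroxyl in one operation.

Step 7
Reactants: 13 (2R,3S)-1,2-bis(tert-butyldimethylsilyloxy)-3,7-dimethyloct-6-ene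
Product: 14 (2E,6S,7R)-7,8-bis(tert-butyldimethylsilyloxy)-2,6-dimethyloct-2-en-1-ol
Conditions: SeO2 (cat.), t-BuOOH, CH2Cl2, 0 °C → rt
Reagents that add atoms: tert-butyl hydroperoxide, CC(C)(C)OO (terminal oxidant); selenium dioxide, O=[Se]=O (catalytic oxygen carrier)
Why: Selenium dioxide allylic oxidation (ene reaction, then 2,3-sigmatropic shift) is selective for the (E)-methyl group of a gem-dimethyl alkene terminus and should give the (E)-allylic alcohol, any over-oxidised enal being separable.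

Step 8
Reactants: 14 (2E,6S,7R)-7,8-bis(tert-butyldimethylsilyloxy)-2,6-dimethyloct-2-en-1-ol
Product: 15 (2E,6S,7R)-1-bromo-7,8-bis(tert-butyldimethylsilyloxy)-2,6-dimethyloct-2-ene
Conditions: CBr4, PPh3, CH2Cl2, −20 → 0 °C
Reagents that add atoms: carbon tetrabromide, BrC(Br)(Br)Br
Why: The Appel reaction converts the primary allylic alcohol to the bromide under neutral conditions without allylic transposition, and the silyl ethers should survive the short cold reaction.

Step 9
Reactants: 15 (2E,6S,7R)-1-bromo-7,8-bis(tert-butyldimethylsilyloxy)-2,6-dimethyloct-2-ene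
Product: 16 (2R,3S,6E)-1,2-bis(tert-butyldimethylsilyloxy)-3,7-dimethyldeca-6,9-diene
Conditions: CH2=CHMgBr, CuI (10 mol %), THF, −30 → 0 °C
Reagents that add atoms: vinylmagnesium bromide, C=C[Mg]Br
Why: Copper-catalysed Grignard coupling with a primary allylic bromide under cuprate-forming conditions (THF, low temperature, excess Grignard) should substitute at the unhindered CH2 carbon (SN2) with the (E)-alkene retained, giving the skipped diene.

Step 10
Reactants: 16 (2R,3S,6E)-1,2-bis(tert-butyldimethylsilyloxy)-3,7-dimethyldeca-6,9-diene; 5 4-bromo-2-(furan-3-ylmethyl)furan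
Product: 18 4-[(4E,8S,9R)-9,10-bis(tert-butyldimethylsilyloxy)-4,8-dimethyldec-4-en-1-yl]-2-(furan-3-ylmethyl)furan, via B-alkyl-9-BBN borane 17 (not isolated)
Conditions: 9-BBN, THF, 0 °C → rt; then 5, PdCl2(dppf) (5 mol %), aq. K3PO4, DMF, 50 °C
Reagents that add atoms: none
Why: Hydroboration with bulky 9-BBN is selective for the terminal alkene (anti-Markovnikov), and the B-alkyl Suzuki–Miyaura coupling of the resulting borane with the β-bromofuran under a divalent-palladium precatalyst and aqueous phosphate should leave silyl ethers, the trisubstituted alkene and both furans untouched.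

Step 11
Reactants: 18 4-[(4E,8S,9R)-9,10-bis(tert-butyldimethylsilyloxy)-4,8-dimethyldec-4-en-1-yl]-2-(furan-3-ylmethyl)furan
Product: 19 (2R,3S,6E)-2-(tert-butyldimethylsilyloxy)-10-[5-(furan-3-ylmethyl)furan-3-yl]-3,7-dimethyldec-6-en-1-ol
Conditions: HF·pyridine, pyridine, THF, 0 °C
Reagents that add atoms: none
Why: Buffered fluoride desilylation removes the unhindered primary silyl ether much faster than the secondary one flanked by two branched carbons, and the furans tolerate the weakly acidic medium.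

Step 12
Reactants: 19 (2R,3S,6E)-2-(tert-butyldimethylsilyloxy)-10-[5-(furan-3-ylmethyl)furan-3-yl]-3,7-dimethyldec-6-en-1-ol
Product: 20 (2R,3S,6E)-2-(tert-butyldimethylsilyloxy)-10-[5-(furan-3-ylmethyl)furan-3-yl]-3,7-dimethyldec-6-enal
Conditions: Dess–Martin periodinane, pyridine, CH2Cl2, 0 °C → rt
Reagents that add atoms: none
Why: Dess–Martin oxidation under pyridine buffering should give the α-silyloxy aldehyde without epimerisation or over-oxidation, and the aldehyde would be used at once without chromatography.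

Step 13
Reactants: 8 methyl (E)-3-methoxy-2-methylacrylate; 20 (2R,3S,6E)-2-(tert-butyldimethylsilyloxy)-10-[5-(furan-3-ylmethyl)furan-3-yl]-3,7-dimethyldec-6-enal
Product: 23 (5R)-5-[(1R,2S,5E)-1-(tert-butyldimethylsilyloxy)-9-[5-(furan-3-ylmethyl)furan-3-yl]-2,6-dimethylnon-5-en-1-yl]-4-methoxy-3-methylfuran-2(5H)-one, via vinyllithium 21 (not isolated), via lithium alkoxide 22 (not isolated)
Conditions: 8, LiN(iPr)2 (LDA), THF, −90 °C; then 20, −90 → −40 °C; AcOH
Reagents that add atoms: none
Why: LDA removes the C3 hydrogen of 8 at −90 °C to give vinyllithium 21, held cis to the ester by chelation, which adds to the aldehyde carbon (C3–C4), and the lithium alkoxide 22 then attacks the neighbouring ester with loss of methoxide (O1–C1). The closest known reaction type is the addition of β-lithio-β-methoxyacrylates to aldehydes with spontaneous lactonisation to 4-methoxybutenolides, a formal (3+2) annulation. Ring A closes by 5-exo-trig acyl substitution. The new centre C4 is set (R) by the adjacent centre C5 through the polar Felkin–Anh model: the C5–O bond stands perpendicular to the carbonyl and anti to the incoming carbon, which passes the C5 hydrogen and not the C6 branch. The step needs 4,5-anti facial selectivity, which the bulky non-chelating tert-butyldimethylsilyl ether with a lithium counter-ion in THF should secure, and chemoselectivity for the aldehyde, which holds because furans, alkene and silyl ether are inert to the vinyllithium at this temperature.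

Step 14
Reactants: 23 (5R)-5-[(1R,2S,5E)-1-(tert-butyldimethylsilyloxy)-9-[5-(furan-3-ylmethyl)furan-3-yl]-2,6-dimethylnon-5-en-1-yl]-4-methoxy-3-methylfuran-2(5H)-one
Product: 24 (5R)-5-[(1R,2S,5E)-9-[5-(furan-3-ylmethyl)furan-3-yl]-1-hydroxy-2,6-dimethylnon-5-en-1-yl]-4-methoxy-3-methylfuran-2(5H)-one
Conditions: HF·pyridine, THF, 0 °C → rt
Reagents that add atoms: none
Why: Fluoride desilylation under weakly acidic conditions frees the C5 hydroxyl while avoiding base-induced epimerisation at C4, retro-aldol cleavage and translactonisation.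

Step 15
Reactants: 24 (5R)-5-[(1R,2S,5E)-9-[5-(furan-3-ylmethyl)furan-3-yl]-1-hydroxy-2,6-dimethylnon-5-en-1-yl]-4-methoxy-3-methylfuran-2(5H)-one
Product: 26 (5E)-5-[(2S,5E)-9-[5-(furan-3-ylmethyl)furan-3-yl]-2,6-dimethylnon-5-en-1-ylidene]-4-methoxy-3-methylfuran-2(5H)-one, via secondary triflate 25 (not isolated)
Conditions: Tf2O, pyridine, CH2Cl2, −78 °C → rt
Reagents that add atoms: none
Why: Triflation followed by concerted E2 anti-elimination with the weak base pyridine should be stereospecific, and since in the 4R,5R isomer H-4 and the C5 oxygen are antiperiplanar only when C6 lies on the C3 side, the (E)-alkylidene is expected, the weak base disfavouring a stereorandom E1cB path through the furanolate.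

Step 16
Reactants: 26 (5E)-5-[(2S,5E)-9-[5-(furan-3-ylmethyl)furan-3-yl]-2,6-dimethylnon-5-en-1-ylidene]-4-methoxy-3-methylfuran-2(5H)-one
Product: 28 (5E)-5-[(2S,5E)-9-[5-(furan-3-ylmethyl)furan-3-yl]-2,6-dimethylnon-5-en-1-ylidene]-4-hydroxy-3-methylfuran-2(5H)-one, via lithium tetronate 27 (not isolated)
Conditions: LiCl, DMSO, 60 °C; then cold dilute aq. HCl
Reagents that add atoms: none
Why: Krapcho-type SN2 O-demethylation, in which chloride attacks the methyl group of the vinylogous carbonate and releases the stabilised tetronate, would be run warm and not hot, under argon and in the dark, to preserve the (E)-alkylidene.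

Step 17
Reactants: 28 (5E)-5-[(2S,5E)-9-[5-(furan-3-ylmethyl)furan-3-yl]-2,6-dimethylnon-5-en-1-ylidene]-4-hydroxy-3-methylfuran-2(5H)-one
Product: 30 (2E)-2-[(2S,5E)-9-[5-(furan-3-ylmethyl)furan-3-yl]-2,6-dimethylnon-5-en-1-ylidene]-4-methyl-5-oxo-2,5-dihydrofuran-3-yl hydrogen sulfate, via pyridinium sulfate 29 (not isolated)
Conditions: SO3·pyridine, pyridine, 0 °C → rt; then Dowex 50W (H+ form), MeOH, 0 °C
Reagents that add atoms: sulfur trioxide–pyridine complex, [O-]S(=O)(=O)[n+]1ccccc1
Why: O-Sulfation of the acidic enol hydroxyl by the SO3–amine complex, as for phenols, should be far faster at 0 °C than C-sulfonation of the furans, and cold proton exchange on the acidic resin converts the pyridinium salt into the hydrogen sulfate.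

Compound list
1 | 3-bromofuran | Brc1ccoc1 | starting material
2 | 4-bromofuran-2-carbaldehyde | O=Cc1cc(Br)co1 | starting material
3 | furan-3-yllithium (formed in the flask) | [Li]c1ccoc1 | intermediate
4 | rac-(4-bromofuran-2-yl)(furan-3-yl)methanol | OC(c1ccoc1)c1cc(Br)co1 | intermediate
5 | 4-bromo-2-(furan-3-ylmethyl)furan | Brc1coc(Cc2ccoc2)c1 | intermediate
6 | methyl propionate | CCC(=O)OC | starting material
7 | sodium enolate of methyl 2-formylpropanoate (formed in the flask) | [Na+].[O-]C=C(C)C(=O)OC | intermediate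
8 | methyl (E)-3-methoxy-2-methylacrylate | CO/C=C(C)/C(=O)OC | intermediate
9 | (S)-citronellal | O=CC[C@@H](C)CCC=C(C)C | starting material
10 | (2R,3S)-3,7-dimethyl-2-(phenylaminooxy)oct-6-enal (formed in the flask) | O=C[C@H](ONc1ccccc1)[C@@H](C)CCC=C(C)C | intermediate
11 | (2R,3S)-3,7-dimethyl-2-(phenylaminooxy)oct-6-en-1-ol | OC[C@H](ONc1ccccc1)[C@@H](C)CCC=C(C)C | intermediate
12 | (2R,3S)-3,7-dimethyloct-6-ene-1,2-diol | OC[C@H](O)[C@@H](C)CCC=C(C)C | intermediate
13 | (2R,3S)-1,2-bis(tert-butyldimethylsilyloxy)-3,7-dimethyloct-6-ene | CC(C)(C)[Si](C)(C)OC[C@H](O[Si](C)(C)C(C)(C)C)[C@@H](C)CCC=C(C)C | intermediate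
14 | (2E,6S,7R)-7,8-bis(tert-butyldimethylsilyloxy)-2,6-dimethyloct-2-en-1-ol | CC(C)(C)[Si](C)(C)OC[C@H](O[Si](C)(C)C(C)(C)C)[C@@H](C)CC/C=C(\C)CO | intermediate
15 | (2E,6S,7R)-1-bromo-7,8-bis(tert-butyldimethylsilyloxy)-2,6-dimethyloct-2-ene | CC(C)(C)[Si](C)(C)OC[C@H](O[Si](C)(C)C(C)(C)C)[C@@H](C)CC/C=C(\C)CBr | intermediate
16 | (2R,3S,6E)-1,2-bis(tert-butyldimethylsilyloxy)-3,7-dimethyldeca-6,9-diene | CC(C)(C)[Si](C)(C)OC[C@H](O[Si](C)(C)C(C)(C)C)[C@@H](C)CC/C=C(\C)CC=C | intermediate
17 | 9-[(4E,8S,9R)-9,10-bis(tert-butyldimethylsilyloxy)-4,8-dimethyldec-4-en-1-yl]-9-borabicyclo[3.3.1]nonane (formed in the flask) | CC(C)(C)[Si](C)(C)OC[C@H](O[Si](C)(C)C(C)(C)C)[C@@H](C)CC/C=C(\C)CCCB1C2CCCC1CCC2 | intermediate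
18 | 4-[(4E,8S,9R)-9,10-bis(tert-butyldimethylsilyloxy)-4,8-dimethyldec-4-en-1-yl]-2-(furan-3-ylmethyl)furan | CC(C)(C)[Si](C)(C)OC[C@H](O[Si](C)(C)C(C)(C)C)[C@@H](C)CC/C=C(\C)CCCc1coc(Cc2ccoc2)c1 | intermediate
19 | (2R,3S,6E)-2-(tert-butyldimethylsilyloxy)-10-[5-(furan-3-ylmethyl)furan-3-yl]-3,7-dimethyldec-6-en-1-ol | OC[C@H](O[Si](C)(C)C(C)(C)C)[C@@H](C)CC/C=C(\C)CCCc1coc(Cc2ccoc2)c1 | intermediate
20 | (2R,3S,6E)-2-(tert-butyldimethylsilyloxy)-10-[5-(furan-3-ylmethyl)furan-3-yl]-3,7-dimethyldec-6-enal | O=C[C@H](O[Si](C)(C)C(C)(C)C)[C@@H](C)CC/C=C(\C)CCCc1coc(Cc2ccoc2)c1 | intermediate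
21 | methyl (E)-3-lithio-3-methoxy-2-methylprop-2-enoate, lithium cis to the ester (formed in the flask) | CO/C([Li])=C(C)/C(=O)OC | intermediate
22 | lithium alkoxide of methyl (2E,4R,5R,6S,9E)-5-(tert-butyldimethylsilyloxy)-13-[5-(furan-3-ylmethyl)furan-3-yl]-4-hydroxy-3-methoxy-2,6,10-trimethyltrideca-2,9-dienoate (formed in the flask) | [Li+].COC(=O)/C(C)=C(/OC)[C@H]([O-])[C@H](O[Si](C)(C)C(C)(C)C)[C@@H](C)CC/C=C(\C)CCCc1coc(Cc2ccoc2)c1 | intermediate
23 | (5R)-5-[(1R,2S,5E)-1-(tert-butyldimethylsilyloxy)-9-[5-(furan-3-ylmethyl)furan-3-yl]-2,6-dimethylnon-5-en-1-yl]-4-methoxy-3-methylfuran-2(5H)-one | CC1=C(OC)[C@@H]([C@H](O[Si](C)(C)C(C)(C)C)[C@@H](C)CC/C=C(\C)CCCc2coc(Cc3ccoc3)c2)OC1=O | intermediate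
24 | (5R)-5-[(1R,2S,5E)-9-[5-(furan-3-ylmethyl)furan-3-yl]-1-hydroxy-2,6-dimethylnon-5-en-1-yl]-4-methoxy-3-methylfuran-2(5H)-one | CC1=C(OC)[C@@H]([C@H](O)[C@@H](C)CC/C=C(\C)CCCc2coc(Cc3ccoc3)c2)OC1=O | intermediate
25 | (1R,2S,5E)-9-[5-(furan-3-ylmethyl)furan-3-yl]-1-[(2R)-3-methoxy-4-methyl-5-oxo-2,5-dihydrofuran-2-yl]-2,6-dimethylnon-5-en-1-yl trifluoromethanesulfonate (formed in the flask) | CC1=C(OC)[C@@H]([C@H](OS(=O)(=O)C(F)(F)F)[C@@H](C)CC/C=C(\C)CCCc2coc(Cc3ccoc3)c2)OC1=O | intermediate
26 | (5E)-5-[(2S,5E)-9-[5-(furan-3-ylmethyl)furan-3-yl]-2,6-dimethylnon-5-en-1-ylidene]-4-methoxy-3-methylfuran-2(5H)-one | CC1=C(OC)/C(=C\[C@@H](C)CC/C=C(\C)CCCc2coc(Cc3ccoc3)c2)OC1=O | intermediate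
27 | lithium (2E)-2-[(2S,5E)-9-[5-(furan-3-ylmethyl)furan-3-yl]-2,6-dimethylnon-5-en-1-ylidene]-4-methyl-5-oxo-2,5-dihydrofuran-3-olate (formed in the flask) | [Li+].CC1=C([O-])/C(=C\[C@@H](C)CC/C=C(\C)CCCc2coc(Cc3ccoc3)c2)OC1=O | intermediate
28 | (5E)-5-[(2S,5E)-9-[5-(furan-3-ylmethyl)furan-3-yl]-2,6-dimethylnon-5-en-1-ylidene]-4-hydroxy-3-methylfuran-2(5H)-one | CC1=C(O)/C(=C\[C@@H](C)CC/C=C(\C)CCCc2coc(Cc3ccoc3)c2)OC1=O | intermediate
29 | pyridinium (2E)-2-[(2S,5E)-9-[5-(furan-3-ylmethyl)furan-3-yl]-2,6-dimethylnon-5-en-1-ylidene]-4-methyl-5-oxo-2,5-dihydrofuran-3-yl sulfate (formed in the flask) | CC1=C(OS(=O)(=O)[O-])/C(=C\[C@@H](C)CC/C=C(\C)CCCc2coc(Cc3ccoc3)c2)OC1=O.c1cc[nH+]cc1 | intermediate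
30 | (2E)-2-[(2S,5E)-9-[5-(furan-3-ylmethyl)furan-3-yl]-2,6-dimethylnon-5-en-1-ylidene]-4-methyl-5-oxo-2,5-dihydrofuran-3-yl hydrogen sulfate | CC1=C(OS(=O)(=O)O)/C(=C\[C@@H](C)CC/C=C(\C)CCCc2coc(Cc3ccoc3)c2)OC1=O | target

Total step count: 17 (steps 1–2 make bromofuran 5, step 3 makes acrylate 8, steps 4–17 are the main line).
Longest linear sequence: 14 steps, from (S)-citronellal 9 to 30 (steps 4–17).

Steps most likely to fail

Step 13. The facial selectivity at the aldehyde may erode, because chelated or Cornforth-type transition states can compete with the polar Felkin–Anh one, and any loss passes straight into the alkene geometry; the fragile vinyllithium may also decompose before it adds. The fallback replaces facial control in C–C bond formation by chelation control in hydride delivery; it sets out from 19 and comes back at 24. Alcohol 19 would be oxidised (TEMPO, 2,2,6,6-tetramethylpiperidin-1-oxyl, catalytic; PhI(OAc)2; MeCN/H2O) to (2R,3S,6E)-2-(tert-butyldimethylsilyloxy)-10-[5-(furan-3-ylmethyl)furan-3-yl]-3,7-dimethyldec-6-enoic acid F1 and condensed with MeNHOMe·HCl (EDC·HCl, iPr2NEt) to (2R,3S,6E)-2-(tert-butyldimethylsilyloxy)-10-[5-(furan-3-ylmethyl)furan-3-yl]-N-methoxy-N,3,7-trimethyldec-6-enamide F2. Acylation of vinyllithium 21 by this amide at −90 °C would give methyl (2E,5R,6S,9E)-5-(tert-butyldimethylsilyloxy)-13-[5-(furan-3-ylmethyl)furan-3-yl]-3-methoxy-2,6,10-trimethyl-4-oxotrideca-2,9-dienoate F3, and HF·pyridine would free methyl (2E,5R,6S,9E)-13-[5-(furan-3-ylmethyl)furan-3-yl]-5-hydroxy-3-methoxy-2,6,10-trimethyl-4-oxotrideca-2,9-dienoate F4. Zn(BH4)2 in Et2O at −20 °C would then reduce the ketone through the zinc chelate of the C5 hydroxyl and the C4 carbonyl, hydride entering from the side of the C5 hydrogen, to give the 4,5-anti diol, whose C4 hydroxyl closes onto the cis ester to give 24 directly.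

Step 15. Stereospecificity may be lost if the triflate ionises or if C4 is deprotonated before the leaving group departs (E1cB through the furanolate); either path lets the more stable (Z)-alkylidene form, and displacement of the triflate by pyridine is a further drain. The fallback is a redox dehydration in place of a sulfonate elimination; it sets out from 24 and comes back at 26. PPh3 and diethyl azodicarboxylate in THF at 0 °C (Mitsunobu conditions) would turn the hydroxyl into an alkoxyphosphonium leaving group, which is expelled in an anti-elimination under neutral conditions with no sulfonate ester and no free amine base present. No new isolable compound is involved.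

Step 16. The strained (E)-alkylidene may isomerise to (Z) during the warm nucleophilic demethylation, by reversible addition of chloride at C5 or by equilibration of the tetronate, and the cleavage may stay incomplete. The fallback exchanges the methyl group for an allyl group before the alkene exists; it sets out from 23 and comes back at 28. LiCl in DMSO would be applied to 23, which has no alkylidene to lose, to give (5R)-5-[(1R,2S,5E)-1-(tert-butyldimethylsilyloxy)-9-[5-(furan-3-ylmethyl)furan-3-yl]-2,6-dimethylnon-5-en-1-yl]-4-hydroxy-3-methylfuran-2(5H)-one F5. Mitsunobu O-allylation (allyl alcohol, PPh3, diisopropyl azodicarboxylate) would give (5R)-5-[(1R,2S,5E)-1-(tert-butyldimethylsilyloxy)-9-[5-(furan-3-ylmethyl)furan-3-yl]-2,6-dimethylnon-5-en-1-yl]-3-methyl-4-(prop-2-en-1-yloxy)furan-2(5H)-one F6. HF·pyridine would give (5R)-5-[(1R,2S,5E)-9-[5-(furan-3-ylmethyl)furan-3-yl]-1-hydroxy-2,6-dimethylnon-5-en-1-yl]-3-methyl-4-(prop-2-en-1-yloxy)furan-2(5H)-one F7, and Tf2O with pyridine would give (5E)-5-[(2S,5E)-9-[5-(furan-3-ylmethyl)furan-3-yl]-2,6-dimethylnon-5-en-1-ylidene]-3-methyl-4-(prop-2-en-1-yloxy)furan-2(5H)-one F8. Pd(PPh3)4 (catalytic, zerovalent palladium) with morpholine in THF at rt would then remove the allyl group under neutral conditions to give 28.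

Further compounds
F1 | step 13 | (2R,3S,6E)-2-(tert-butyldimethylsilyloxy)-10-[5-(furan-3-ylmethyl)furan-3-yl]-3,7-dimethyldec-6-enoic acid | O=C(O)[C@H](O[Si](C)(C)C(C)(C)C)[C@@H](C)CC/C=C(\C)CCCc1coc(Cc2ccoc2)c1
F2 | step 13 | (2R,3S,6E)-2-(tert-butyldimethylsilyloxy)-10-[5-(furan-3-ylmethyl)furan-3-yl]-N-methoxy-N,3,7-trimethyldec-6-enamide | CON(C)C(=O)[C@H](O[Si](C)(C)C(C)(C)C)[C@@H](C)CC/C=C(\C)CCCc1coc(Cc2ccoc2)c1
F3 | step 13 | methyl (2E,5R,6S,9E)-5-(tert-butyldimethylsilyloxy)-13-[5-(furan-3-ylmethyl)furan-3-yl]-3-methoxy-2,6,10-trimethyl-4-oxotrideca-2,9-dienoate | COC(=O)/C(C)=C(/OC)C(=O)[C@H](O[Si](C)(C)C(C)(C)C)[C@@H](C)CC/C=C(\C)CCCc1coc(Cc2ccoc2)c1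
F4 | step 13 | methyl (2E,5R,6S,9E)-13-[5-(furan-3-ylmethyl)furan-3-yl]-5-hydroxy-3-methoxy-2,6,10-trimethyl-4-oxotrideca-2,9-dienoate | COC(=O)/C(C)=C(/OC)C(=O)[C@H](O)[C@@H](C)CC/C=C(\C)CCCc1coc(Cc2ccoc2)c1
F0 | step 15 | none | none
F5 | step 16 | (5R)-5-[(1R,2S,5E)-1-(tert-butyldimethylsilyloxy)-9-[5-(furan-3-ylmethyl)furan-3-yl]-2,6-dimethylnon-5-en-1-yl]-4-hydroxy-3-methylfuran-2(5H)-one | CC1=C(O)[C@@H]([C@H](O[Si](C)(C)C(C)(C)C)[C@@H](C)CC/C=C(\C)CCCc2coc(Cc3ccoc3)c2)OC1=O
F6 | step 16 | (5R)-5-[(1R,2S,5E)-1-(tert-butyldimethylsilyloxy)-9-[5-(furan-3-ylmethyl)furan-3-yl]-2,6-dimethylnon-5-en-1-yl]-3-methyl-4-(prop-2-en-1-yloxy)furan-2(5H)-one | CC1=C(OCC=C)[C@@H]([C@H](O[Si](C)(C)C(C)(C)C)[C@@H](C)CC/C=C(\C)CCCc2coc(Cc3ccoc3)c2)OC1=O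
F7 | step 16 | (5R)-5-[(1R,2S,5E)-9-[5-(furan-3-ylmethyl)furan-3-yl]-1-hydroxy-2,6-dimethylnon-5-en-1-yl]-3-methyl-4-(prop-2-en-1-yloxy)furan-2(5H)-one | CC1=C(OCC=C)[C@@H]([C@H](O)[C@@H](C)CC/C=C(\C)CCCc2coc(Cc3ccoc3)c2)OC1=O
F8 | step 16 | (5E)-5-[(2S,5E)-9-[5-(furan-3-ylmethyl)furan-3-yl]-2,6-dimethylnon-5-en-1-ylidene]-3-methyl-4-(prop-2-en-1-yloxy)furan-2(5H)-one | CC1=C(OCC=C)/C(=C\[C@@H](C)CC/C=C(\C)CCCc2coc(Cc3ccoc3)c2)OC1=O
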